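Under the overall G + Q → Z, each Z takes one Q, so [Q] + [Z] stays at the charge of Q, written Qc. That balance is what you can bracket the north-east run with.

| setting | west | north | south-east | north-east |
|---|---|---|---|---|
| G | 250 mM | 250 mM | 120 mM | 250 mM |
| Q | 625 mM | 310 mM | 625 mM | 96.0 mM |
| time |  |  |  | 18 min |

| run | time / min | [Z] / mM |
|---|---|---|
| west run | 0.80 | 12.2 |
| west run | 2.4 | 33.1 |
| west run | 4.6 | 55.3 |
| west run | 7.4 | 79.0 |
| west run | 11 | 98.0 |
| west run | 14 | 108.2 |
| west run | 18 | 120.1 |
| north run | 0.80 | 3.7 |
| north run | 2.4 | 20.7 |
| north run | 4.6 | 29.0 |
| north run | 7.4 | 47.3 |
| north run | 11 | 57.6 |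
| north run | 14 | 60.8 |
| north run | 18 | 68.5 |
| south-east run | 0.80 | 2.8 |
| south-east run | 2.4 | 15.8 |
| south-east run | 4.6 | 28.8 |
| south-east run | 7.4 | 39.9 |
| south-east run | 11 | 48.5 |
| south-east run | 14 | 54.7 |
| south-east run | 18 | 61.2 |

(each reading ± 2 mM)

1. how the opening rate goes with [G] round the charge of the west run: the exponent of the rate at two percent of G gone to Z (one fixed amount of Z, the same in the runs compared)
2. how the opening rate goes with [Q] round the charge of the west run: the exponent of the rate at two percent of G gone to Z
3. Z in the north-east run at 18 min, as a share of the G charged
4. which of these the readings show (the substrate pairs with itself / nothing beyond the main steps / the substrate is lost by itself / the product binds the second partner / the product speeds the reaction)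

- Overall: G + Q -> Z.
- Constant volume, constant temperature.
- "The second partner" is Q.
- An order is taken over about fifteen percent of the charge, up and down.

The north-east run holds less Q than G, so by the charges Q is the limiting reagent, and Z cannot pass 38.4 % of the G charged. To tighten this, take D = ln(Qc/(Qc − Z)), which the west run reads as 0.213 at 18 min: this is the Q exposure, the logarithmic loss of the reagent. With the Q charge cut to half, the north run reads D = 0.250, so I treat the rate as first order in Q and D as set by the G present.

The north run's D is the higher, and I put that down to its smaller Z at 18 min, which spends less G. The north-east run should spend less again, so the north run's D gives my estimated floor: 21.2 mM, or 8.49 % of the G charged. For an estimated top, [G] can only fall, so I hold the west run's pace of D over its first 2.4 min for the whole 18 min. That gives D = 0.408 and 12.9 %. Continuing the step in D from west to north down to the floor's Z, I get D = 0.283 and commit to 9.46 %.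

The forecast says 10.1 %, which lies inside my bracket and above my figure. It gives orders 1.03 in G and 1.02 in Q, and its choice is the substrate is lost by itself: “G must be decaying first-order by itself”.

    G + Q → Z (0.1068 M⁻¹ min⁻¹)
    G → Lx (0.04668 min⁻¹)

The north-east run gives 10.0 %, inside the bracket, with orders 1.0 and 1.0, and the readings show the substrate is lost by itself. Fitted with nothing beyond the main steps, they leave a root mean square residual of 2.9 in units of the scatter. The north-east exposure comes to D = 0.303, higher than the west run's. The south-east run, charged with about half the G of the west run, reads D = 0.103 at 18 min, half the west value.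

The runs were generated by integration for an exercise, and the scatter is random.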